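**Plan**
- Retrosynthesis: the methylene bridge is cut at the ring B C6–CH2 bond, giving a ring A Mannich base (aminomethylated propionylfilicinic acid) and 8-propionyl-5,7-dihydroxy-2,2-dimethylchromene.
- In the chromene, the C8–acyl bond, the two ether groups and the pyran O1–C2 bond are taken back to a prenylated phenol. Ring B is then cut at C4a–C8a and C5–C6 into 3-ethoxycyclobutenone and a prenyl-substituted siloxyalkyne.
- Enabling feature: ring B carries oxygens at C8a, C5 and C7 (1,3,5) separated by three different carbons (C4a, C6, C8). The benzannulation delivers them as free OH (C8a), silyl ether (C5) and ethyl ether (C7), with the prenyl carbon (C4a) beside the only free hydroxyl.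
- Forward: ring B by benzannulation, then the pyran ring (DDQ), C8 acylation (directed lithiation), and unmasking of the C7 and C5 hydroxyls. Ring A is made separately by gem-dimethylation of phloropropiophenone and a Mannich reaction, and the two rings are joined last.
- Stereochemistry: the target has no stereocentre; the chromene alkene is cis by ring constraint, so nothing has to be controlled.

Key step: step 3

Remark: ring B is numbered as a 2H-chromene (O1, C2 to C8a) throughout, and ring A is written in the enol tautomer of the target SMILES.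

Step 1
Reactants: 1 ethoxyacetylene; 2 acetyl chloride
Product: 4 3-ethoxycyclobut-2-en-1-one, via ketene 3 (not isolated)
Conditions: Et3N, CH2Cl2, 0 °C → rt; product kept cold and used promptly
Reagents that add atoms: none
Why: Triethylamine dehydrochlorinates the acid chloride to ketene, which undergoes the known ketene–alkoxyalkyne [2+2] cycloaddition, the nucleophilic terminal carbon of the ynol ether bonding to the ketene carbonyl carbon so that the ethoxy group ends at C3 of the cyclobutenone.

Step 2
Reactants: 5 ethyl 4-methylpent-3-enoate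
Product: 8 triisopropyl[(5-methylhex-4-en-1-yn-1-yl)oxy]silane, via dibromoenolate 6 (not isolated), via lithium ynolate 7 (not isolated)
Conditions: CH2Br2, lithium 2,2,6,6-tetramethylpiperidide (LiTMP, 2 equiv), THF, −78 °C; n-BuLi, −78 °C → rt; i-Pr3SiCl, −78 °C → rt
Reagents that add atoms: dibromomethane, BrCBr; triisopropylsilyl chloride, CC(C)[Si](Cl)(C(C)C)C(C)C
Why: Kowalski ester homologation: dibromomethyllithium adds to the ester, the dibromoketone is deprotonated to enolate 6, bromine–lithium exchange triggers the carbenoid rearrangement to ynolate 7, and the bulky chlorosilane silylates the ynolate on oxygen to give the siloxyalkyne.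

Step 3
Reactants: 4 3-ethoxycyclobut-2-en-1-one; 8 triisopropyl[(5-methylhex-4-en-1-yn-1-yl)oxy]silane
Product: 13 5-ethoxy-2-(3-methylbut-2-en-1-yl)-3-[(triisopropylsilyl)oxy]phenol, via vinylketene 9 (not isolated), via vinylcyclobutenone 10 (not isolated), via dienylketene 11 (not isolated), via cyclohexadienone 12 (not isolated)
Conditions: toluene, 80 °C, then 110 °C
Reagents that add atoms: none
Why: Danheiser benzannulation (cyclobutenone–siloxyalkyne aromatic annulation, here with a 3-alkoxycyclobutenone): 4π electrocyclic opening of 4 gives vinylketene 9, whose carbonyl carbon is attacked by the nucleophilic prenyl-bearing alkyne carbon in a [2+2] cycloaddition to give 10, which reopens to dienylketene 11. Ring B is then closed by a thermal disrotatory 6π electrocyclisation of 11, which re-forms the bond between the former C1 and C4 of the cyclobutenone to give dienone 12, and tautomerisation gives the phenol. The new skeletal bonds are C4a–C8a (ketene carbon to prenyl-bearing carbon) and C5–C6 (siloxy carbon to the cyclobutenone CH). No stereocentre is formed. The step needs regioselectivity in the ketene–alkyne cycloaddition, and the polarisation of the ynol ether (alkyl-substituted carbon nucleophilic, oxygen-substituted carbon electrophilic) secures it, so the prenyl group ends between the free hydroxyl and the siloxy group and the three oxygens emerge as OH, OSi(i-Pr)3 and OEt.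

Step 4
Reactants: 13 5-ethoxy-2-(3-methylbut-2-en-1-yl)-3-[(triisopropylsilyl)oxy]phenol
Product: 15 7-ethoxy-2,2-dimethyl-5-[(triisopropylsilyl)oxy]-2H-chromene, via quinone methide 14 (not isolated)
Conditions: DDQ, benzene, 80 °C
Reagents that add atoms: none
Why: Known oxidative cyclisation of o-prenylphenols: DDQ abstracts hydride from the benzylic, allylic methylene to give o-quinone methide 14, which closes the pyran by oxa-6π electrocyclisation, and since only the ketene-derived hydroxyl is free the pyran oxygen is fixed at that position.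

Step 5
Reactants: 15 7-ethoxy-2,2-dimethyl-5-[(triisopropylsilyl)oxy]-2H-chromene
Product: 17 1-{7-ethoxy-2,2-dimethyl-5-[(triisopropylsilyl)oxy]-2H-chromen-8-yl}propan-1-one, via aryllithium 16 (not isolated)
Conditions: n-BuLi, THF, 0 °C; EtC(O)N(OMe)Me, −78 °C → rt; H2O
Reagents that add atoms: N-methoxy-N-methylpropanamide, CCC(=O)N(C)OC
Why: Directed ortho-metalation: C8–H lies between the pyran oxygen and the ethoxy group (the cooperative site of a 1,3-dialkoxyarene), whereas C6–H is shielded by the bulky, poorly coordinating triisopropylsilyloxy group, and the aryllithium is acylated by the Weinreb amide, which gives the ketone without over-addition.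

Step 6
Reactants: 17 1-{7-ethoxy-2,2-dimethyl-5-[(triisopropylsilyl)oxy]-2H-chromen-8-yl}propan-1-one
Product: 18 1-{7-hydroxy-2,2-dimethyl-5-[(triisopropylsilyl)oxy]-2H-chromen-8-yl}propan-1-one
Conditions: BCl3, CH2Cl2, −78 → 0 °C; aq. NaHCO3
Reagents that add atoms: none
Why: Chelation-assisted ether cleavage: BCl3 binds the ketone oxygen and the adjacent ethoxy oxygen in a six-membered chelate and chloride removes the ethyl group, a selectivity well known for alkoxy groups ortho to aryl ketones, while the silyl ether para to the ketone has no such assistance.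

Step 7
Reactants: 18 1-{7-hydroxy-2,2-dimethyl-5-[(triisopropylsilyl)oxy]-2H-chromen-8-yl}propan-1-one
Product: 19 1-(5,7-dihydroxy-2,2-dimethyl-2H-chromen-8-yl)propan-1-one
Conditions: TBAF, AcOH, THF, 0 °C
Reagents that add atoms: none
Why: Fluoride-mediated desilylation of the aryl silyl ether, buffered with acetic acid so that the acidic acylphloroglucinol is not left as a free phenoxide; the chromene and the ketone are inert.

Step 8
Reactants: 20 1-(2,4,6-trihydroxyphenyl)propan-1-one
Product: 21 3,5-dihydroxy-4,4-dimethyl-2-propanoylcyclohexa-2,5-dien-1-one (propionylfilicinic acid)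
Conditions: NaOMe, MeI (about 2 equiv), MeOH, 0 °C → rt; aq. HCl
Reagents that add atoms: iodomethane, CI
Why: Dearomatising C-methylation of an acylphloroglucinol: the phenoxide is alkylated twice at the same ring carbon to give the gem-dimethyl filicinic acid core, a long-established reaction in which the amount of iodomethane limits over-methylation.

Step 9
Reactants: 21 3,5-dihydroxy-4,4-dimethyl-2-propanoylcyclohexa-2,5-dien-1-one
Product: 22 6-[(dimethylamino)methyl]-3,5-dihydroxy-4,4-dimethyl-2-propanoylcyclohexa-2,5-dien-1-one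
Conditions: dimethylmethylideneammonium iodide (Eschenmoser's salt), Et3N, CH2Cl2, 0 °C → rt
Reagents that add atoms: dimethylmethylideneammonium iodide, C=[N+](C)C.[I-]
Why: Mannich reaction: the enolised cyclic triketone reacts through its only unsubstituted ring carbon (C6) with the preformed iminium ion, giving a zwitterionic aminomethyl derivative that stores the bridge carbon on ring A.

Step 10
Reactants: 19 1-(5,7-dihydroxy-2,2-dimethyl-2H-chromen-8-yl)propan-1-one; 22 6-[(dimethylamino)methyl]-3,5-dihydroxy-4,4-dimethyl-2-propanoylcyclohexa-2,5-dien-1-one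
Product: 24 3,5-dihydroxy-6-[(5,7-dihydroxy-2,2-dimethyl-8-propanoyl-2H-chromen-6-yl)methyl]-4,4-dimethyl-2-propanoylcyclohexa-2,5-dien-1-one, via methylidene trione 23 (not isolated)
Conditions: 1,4-dioxane, 80 °C
Reagents that add atoms: none
Why: On warming the Mannich base loses dimethylamine to the exocyclic enone 23, a quinone-methide-like Michael acceptor, which is intercepted by C6 of 19 (the only free arene carbon, flanked by two hydroxyls) in a Mannich-base alkylation, that is a Friedel–Crafts-type conjugate addition that forms the methylene bridge.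

**Compound list**
1 | ethoxyacetylene | CCOC#C | starting material
2 | acetyl chloride | CC(=O)Cl | starting material
3 | ketene | C=C=O | intermediate
4 | 3-ethoxycyclobut-2-en-1-one | CCOC1=CC(=O)C1 | intermediate
5 | ethyl 4-methylpent-3-enoate | CCOC(=O)CC=C(C)C | starting material
6 | lithium 1,1-dibromo-5-methylhexa-1,4-dien-2-olate | [Li+].[O-]C(CC=C(C)C)=C(Br)Br | intermediate
7 | lithium 5-methylhex-4-en-1-yn-1-olate | [Li+].[O-]C#CCC=C(C)C | intermediate
8 | triisopropyl[(5-methylhex-4-en-1-yn-1-yl)oxy]silane | CC(C)=CCC#CO[Si](C(C)C)(C(C)C)C(C)C | intermediate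
9 | 3-ethoxybuta-1,3-dien-1-one | C=C(OCC)C=C=O | intermediate
10 | 4-(1-ethoxyethenyl)-2-(3-methylbut-2-en-1-yl)-3-[(triisopropylsilyl)oxy]cyclobut-2-en-1-one (racemic) | O=C1C(CC=C(C)C)=C(O[Si](C(C)C)(C(C)C)C(C)C)C1C(=C)OCC | intermediate
11 | (3E)-5-ethoxy-2-(3-methylbut-2-en-1-yl)-3-[(triisopropylsilyl)oxy]hexa-1,3,5-trien-1-one | O=C=C(CC=C(C)C)/C(O[Si](C(C)C)(C(C)C)C(C)C)=C\C(=C)OCC | intermediate
12 | 5-ethoxy-2-(3-methylbut-2-en-1-yl)-3-[(triisopropylsilyl)oxy]cyclohexa-2,4-dien-1-one | O=C1CC(OCC)=CC(O[Si](C(C)C)(C(C)C)C(C)C)=C1CC=C(C)C | intermediate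
13 | 5-ethoxy-2-(3-methylbut-2-en-1-yl)-3-[(triisopropylsilyl)oxy]phenol | CCOc1cc(O)c(CC=C(C)C)c(O[Si](C(C)C)(C(C)C)C(C)C)c1 | intermediate
14 | (6Z)-3-ethoxy-6-(3-methylbut-2-en-1-ylidene)-5-[(triisopropylsilyl)oxy]cyclohexa-2,4-dien-1-one | CC(C)=C/C=C1\C(=O)C=C(OCC)C=C1O[Si](C(C)C)(C(C)C)C(C)C | intermediate
15 | 7-ethoxy-2,2-dimethyl-5-[(triisopropylsilyl)oxy]-2H-chromene | CCOc1cc(O[Si](C(C)C)(C(C)C)C(C)C)c2C=CC(C)(C)Oc2c1 | intermediate
16 | {7-ethoxy-2,2-dimethyl-5-[(triisopropylsilyl)oxy]-2H-chromen-8-yl}lithium | [Li]c1c(OCC)cc(O[Si](C(C)C)(C(C)C)C(C)C)c2C=CC(C)(C)Oc12 | intermediate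
17 | 1-{7-ethoxy-2,2-dimethyl-5-[(triisopropylsilyl)oxy]-2H-chromen-8-yl}propan-1-one | CCC(=O)c1c(OCC)cc(O[Si](C(C)C)(C(C)C)C(C)C)c2C=CC(C)(C)Oc12 | intermediate
18 | 1-{7-hydroxy-2,2-dimethyl-5-[(triisopropylsilyl)oxy]-2H-chromen-8-yl}propan-1-one | CCC(=O)c1c(O)cc(O[Si](C(C)C)(C(C)C)C(C)C)c2C=CC(C)(C)Oc12 | intermediate
19 | 1-(5,7-dihydroxy-2,2-dimethyl-2H-chromen-8-yl)propan-1-one | CCC(=O)c1c(O)cc(O)c2C=CC(C)(C)Oc12 | intermediate
20 | 1-(2,4,6-trihydroxyphenyl)propan-1-one | CCC(=O)c1c(O)cc(O)cc1O | starting material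
21 | 3,5-dihydroxy-4,4-dimethyl-2-propanoylcyclohexa-2,5-dien-1-one | CCC(=O)C1=C(O)C(C)(C)C(O)=CC1=O | intermediate
22 | 6-[(dimethylamino)methyl]-3,5-dihydroxy-4,4-dimethyl-2-propanoylcyclohexa-2,5-dien-1-one | CCC(=O)C1=C(O)C(C)(C)C(O)=C(CN(C)C)C1=O | intermediate
23 | 5-hydroxy-6,6-dimethyl-2-methylidene-4-propanoylcyclohex-4-ene-1,3-dione | CCC(=O)C1=C(O)C(C)(C)C(=O)C(=C)C1=O | intermediate
24 | 3,5-dihydroxy-6-[(5,7-dihydroxy-2,2-dimethyl-8-propanoyl-2H-chromen-6-yl)methyl]-4,4-dimethyl-2-propanoylcyclohexa-2,5-dien-1-one | CCC(=O)C1=C(O)C(C)(C)C(O)=C(Cc2c(O)c3c(c(C(=O)CC)c2O)OC(C)(C)C=C3)C1=O | target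

**Step count**
Total: 10 steps. Longest linear sequence: 7 steps (step 1 or 2, then 3, 4, 5, 6, 7, 10).

**Steps most likely to fail**

Step 5. Metalation may occur in part at C6 instead of C8, the silyl group may migrate to carbon after metalation, or the aryllithium may enolise the amide instead of being acylated. The fallback sets out from 13 and uses the free phenol to direct the acyl carbon. Magnesium-mediated ortho-formylation (MgCl2, Et3N, paraformaldehyde, MeCN, reflux) can only occur at the single open ortho position and should give 6-ethoxy-2-hydroxy-3-(3-methylbut-2-en-1-yl)-4-[(triisopropylsilyl)oxy]benzaldehyde F1. Addition of EtMgBr (excess, THF, 0 °C) should give racemic 3-ethoxy-2-(1-hydroxypropyl)-6-(3-methylbut-2-en-1-yl)-5-[(triisopropylsilyl)oxy]phenol F2. Oxidation with MnO2 in CH2Cl2 should give 1-{6-ethoxy-2-hydroxy-3-(3-methylbut-2-en-1-yl)-4-[(triisopropylsilyl)oxy]phenyl}propan-1-one F3. DDQ in benzene then closes the pyran onto the only free hydroxyl, and the route is rejoined at 17.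

Step 6. Boron may chelate the ketone with the pyran oxygen instead of the ethoxy oxygen and ionise the allylic, tertiary O1–C2 bond, opening the chromene, or HCl may add to the C3=C4 alkene. The fallback sets out from 17 and runs the ether cleavage at the chroman oxidation level, where no allylic cation can form and a transiently opened ring re-closes. Hydrogenation (H2, Pd/C, EtOAc) should give 1-{7-ethoxy-2,2-dimethyl-5-[(triisopropylsilyl)oxy]-3,4-dihydro-2H-chromen-8-yl}propan-1-one F4. BCl3 in CH2Cl2 then should give 1-{7-hydroxy-2,2-dimethyl-5-[(triisopropylsilyl)oxy]-3,4-dihydro-2H-chromen-8-yl}propan-1-one F5. DDQ dehydrogenation of the chroman (1,4-dioxane, reflux) re-installs the alkene, and the route is rejoined at 18.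

Step 10. Retro-Mannich exchange may scramble the one-carbon unit and lead to symmetrical methylene-bridged dimers, or the enone may be captured at oxygen instead of carbon. The fallback sets out from 19 and reverses the roles of the two rings. Aminomethylation of 19 at C6 with dimethylmethylideneammonium iodide (CH2Cl2, 0 °C) should give 1-{6-[(dimethylamino)methyl]-5,7-dihydroxy-2,2-dimethyl-2H-chromen-8-yl}propan-1-one F6. Heating F6 with the acidic triketone 21 in 1,4-dioxane should expel dimethylamine to a ring B o-quinone methide, which is captured by the enol carbon C6 of 21, and the route is rejoined at 24.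

**Further compounds**
F1 | step 5 | 6-ethoxy-2-hydroxy-3-(3-methylbut-2-en-1-yl)-4-[(triisopropylsilyl)oxy]benzaldehyde | CCOc1cc(O[Si](C(C)C)(C(C)C)C(C)C)c(CC=C(C)C)c(O)c1C=O
F2 | step 5 | 3-ethoxy-2-(1-hydroxypropyl)-6-(3-methylbut-2-en-1-yl)-5-[(triisopropylsilyl)oxy]phenol (racemic) | CCOc1cc(O[Si](C(C)C)(C(C)C)C(C)C)c(CC=C(C)C)c(O)c1C(O)CC
F3 | step 5 | 1-{6-ethoxy-2-hydroxy-3-(3-methylbut-2-en-1-yl)-4-[(triisopropylsilyl)oxy]phenyl}propan-1-one | CCOc1cc(O[Si](C(C)C)(C(C)C)C(C)C)c(CC=C(C)C)c(O)c1C(=O)CC
F4 | step 6 | 1-{7-ethoxy-2,2-dimethyl-5-[(triisopropylsilyl)oxy]-3,4-dihydro-2H-chromen-8-yl}propan-1-one | CCC(=O)c1c(OCC)cc(O[Si](C(C)C)(C(C)C)C(C)C)c2CCC(C)(C)Oc12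
F5 | step 6 | 1-{7-hydroxy-2,2-dimethyl-5-[(triisopropylsilyl)oxy]-3,4-dihydro-2H-chromen-8-yl}propan-1-one | CCC(=O)c1c(O)cc(O[Si](C(C)C)(C(C)C)C(C)C)c2CCC(C)(C)Oc12
F6 | step 10 | 1-{6-[(dimethylamino)methyl]-5,7-dihydroxy-2,2-dimethyl-2H-chromen-8-yl}propan-1-one | CCC(=O)c1c(O)c(CN(C)C)c(O)c2C=CC(C)(C)Oc12
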